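The reading at 4.0 d comes long after the fast part of these runs, so the flasks can be reckoned at both ends and the ends joined.

| flask | substrate | partner | protic impurity | remark | time |
|---|---|---|---|---|---|
| Saturday's | 0.020 M | 0.014 M | 4 mM | run made earlier |  |
| Monday's | 0.020 M | 0.0070 M | 4 mM | run made earlier |  |
| midnight | 0.020 M (fed, over 2.5 d) | 0.0140 M | 4.00 mM | all else is in the flask from the start; the feed brings no volume worth counting | 4.0 d |
| winter | 0.020 M (fed, over 15 h) | 0.0140 M | 4.00 mM | all else is in the flask from the start; the feed brings no volume worth counting | 4.0 d |
| autumn | 0.020 M | 0.0140 M (fed, over 2.5 d) | 4.00 mM | all else is in the flask from the start; the feed brings no volume worth counting | 4.0 d |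
| summer | 0.020 M | 0.0140 M | 4.00 mM | everything together at the start | 4.0 d |

Saturday's run (percent of the substrate charged)

| time / d | target / % |
|---|---|
| 0.208 | 18.2 |
| 0.625 | 26.2 |
| 1.04 | 27.7 |
| 1.67 | 28.2 |
| 2.50 | 29.1 |
| 3.00 | 29.3 |
| 4.00 | 30.6 |

Monday's run (percent of the substrate charged)

| time / h | target / % |
|---|---|
| 1.50 | 9.2 |
| 2.50 | 11.6 |
| 4.00 | 15.7 |
| 5.00 | 17.7 |
| 8.00 | 23.2 |
| 12.0 | 25.8 |
| 20.0 | 27.4 |

(standard deviation of a reading: 0.5 percentage points)

1. the best flask by amount of target, in percent of the substrate charged; "all alike" if 1.5 percentage points covers them all (midnight / winter / autumn / summer / all alike)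
2. amount of target at the end, in percent of the substrate charged, midnight
3. amount of target at the end, in percent of the substrate charged, winter
4. amount of target at the end, in percent of the substrate charged, autumn
5. amount of target at the end, in percent of the substrate charged, summer

- the numbers in the tables scatter by 0.5 percentage points (one standard deviation)

The late end comes first. Saturday's readings flatten, and the last two average 29.9%. This is the target share: the part of the substrate charged that ends as target once the substrate has passed, a selectivity read from the readings.

But the partner might move it. Monday's run holds half the c(partner) of Saturday's, yet it shows 17.7% at 5.00 h against Saturday's 18.2% at 0.208 d. That gap of 0.5 percentage points is the size of the scatter, so these two readings, taken at the same time, show no dependence of target on c(partner). If the losses are first order in substrate, as Monday's rise suggests, feeding substrate leaves the share unchanged too.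

Now the early end. Monday's first reading, divided by its time and by the share, gives a rough reading of the rate constant of substrate loss, 0.205 /h, so a half-life of about 3.38 h. Midnight's feed stops 36.0 h before the reading, far longer than that half-life. So this reckoning puts midnight, winter, autumn and summer alike at the target share.

The forecast says summer, with midnight 29%, winter 30%, autumn 21% and summer 30.5%: “Feeding partner starves the early reaction”. On autumn and on the best flask it differs from this reckoning.

The flasks give midnight 29.5%, winter 29.9%, autumn 30.1% and summer 30.0%, so the answer is all alike.

    substrate → target (k = 0.0620 /h)
    substrate + partner → intermediate A (k = 0.210 /M/h)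
    substrate → intermediate B (k = 0.140 /h)
    partner + intermediate A ⇌ intermediate C (K = 7.40 /M, k = 4.70 /M/h)
    partner + intermediate B → side product (k = 46.0 /M/h)
    substrate ⇌ dormant form (K = 1.10, k = 0.0290 /h)
    partner + protic impurity → quenched reagent (k = 33.0 /M/h)
    2 partner → self-condensation product (k = 1.90 /M/h)

Autumn's 30.1% stands at the target share 29.9%. Summer stops near that share because substrate also passes into intermediate B: without this step, summer gives 88.4% instead of 30.0%. A neighbour of summer charged with 0.034 M of substrate should, by the same share, make 10.2 mM of target, which is 29.9% of its charge. That neighbour gives 30.0% of its substrate charged.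

(The numbers in the tables are simulated on assumed constants, noise included.)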